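**Remark on the chemistry (assumption):** germacrane numbering is used throughout (ring C1–C10, lactone C11/C12, methyls C13 on C11, C14 on C10, C15 on C4). Both oxiranes of the target are cis with respect to the ring (C2/C9 and C3/C6 on the same side), so a Z,Z-configured chain is carried. Angelic anhydride and 2-(bromomethyl)acrylic acid are taken as purchasable.

## Retrosynthetic overview

1. Both angelates go on last: C6 by Mitsunobu inversion of a 6R alcohol, C11 by alkoxide acylation; the C11 carbinol with its C13 methyl comes from hydration of a C11=C13 exo-methylene lactone.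
2. The ten-membered carbocycle is opened at C6–C7: chromium-mediated intramolecular allylation of a C6 epoxy aldehyde by a 3-(bromomethyl)butenolide (bromide on C13), with the lactone and both oxiranes already in place.
3. Enabling feature: carbinol C6 is bonded to C7, the β-carbon of the γ-lactone ring C7–C11–C12(=O)–O–C8. With C11=C13 the unit C6(OH)–C7–C11(=C13)–C12 is the homoallylic alcohol left by a 2-carboxyallyl metal adding to an aldehyde, and C6 is also the carbonyl carbon of a 4,5-epoxy aldehyde.
4. Seco chain: nerol gives C1–C6 and C15 with the Z-C4=C5 geometry; C10/C14 come from an iodo-Wittig reagent, C7–C9 from (R)-epichlorohydrin, C11–C13 from 2-(bromomethyl)acrylic acid.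
5. Ring order: 4,5-oxirane (Sharpless) → 1,10-oxirane (vanadium, directed by C8–OH) → butenolide (ring-closing metathesis) → ten-membered carbocycle (last).

Key step: step 12

## Route

Step 1
Reactants: 1 nerol
Product: 2 (2S,3R)-2,3-epoxynerol
Conditions: Ti(OiPr)4 (5 mol %), diethyl L-(+)-tartrate (6 mol %), t-BuOOH, 4 Å MS, CH2Cl2, −20 °C
Reagents that add atoms: tert-butyl hydroperoxide CC(C)(C)OO
Why: Sharpless asymmetric epoxidation of the Z-allylic alcohol is reagent-controlled, diethyl L-(+)-tartrate giving the (2S,3R)-epoxy alcohol, which fixes C4 (R) and C5 (S) and leaves the remote trisubstituted alkene untouched because only the titanium-bound allylic alcohol is activated.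

Step 2
Reactants: 2 (2S,3R)-2,3-epoxynerol
Product: 3 TBS ether of epoxynerol
Conditions: TBSCl, imidazole, DMF, 0 °C to rt
Reagents that add atoms: tert-butyldimethylsilyl chloride CC(C)(C)[Si](C)(C)Cl
Why: Imidazole-promoted silylation of the primary alcohol masks the future C6 oxygen through the organometallic steps and creates no stereocentre.

Step 3
Reactants: 3 TBS ether of epoxynerol
Product: 5 C1 aldehyde 3-[(2R,3S)-3-{[tert-butyl(dimethyl)silyl]oxymethyl}-2-methyloxiran-2-yl]propanal, via ozonide 4 (not isolated)
Conditions: O3, CH2Cl2, −78 °C; then Me2S, −78 °C to rt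
Reagents that add atoms: ozone [O-][O+]=O
Why: Ozonolysis with reductive work-up cleaves the only C=C bond left, releasing the C1 aldehyde and acetone, while the oxirane and the silyl ether are inert to ozone.

Step 4
Reactants: 5 C1 aldehyde
Product: 6 (Z)-vinyl iodide tert-butyl({(2S,3R)-3-[(3Z)-4-iodopent-3-en-1-yl]-3-methyloxiran-2-yl}methoxy)dimethylsilane
Conditions: EtPPh3I, n-BuLi, THF; I2, −78 °C; NaN(SiMe3)2, −20 °C; then 5, −78 °C
Reagents that add atoms: ethyltriphenylphosphonium iodide CC[P+](c1ccccc1)(c1ccccc1)c1ccccc1.[I-]; iodine II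
Why: The Stork–Zhao variant of the Wittig olefination with the α-iodo ylide Ph3P=C(I)CH3 is kinetically Z-selective for aliphatic aldehydes, placing iodine cis to the chain so that C10 carries its methyl group (C14) and a handle cis to C2, the geometry of the cis-1,10-oxirane.

Step 5
Reactants: 6 (Z)-vinyl iodide; 7 (R)-epichlorohydrin
Product: 10 chlorohydrin (2R,4Z)-1-chloro-4-methyl-7-[(2R,3S)-3-{[tert-butyl(dimethyl)silyl]oxymethyl}-2-methyloxiran-2-yl]hept-4-en-2-ol, via alkenyllithium 8 (not isolated), via alkenylmagnesium bromide 9 (not isolated)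
Conditions: t-BuLi (2 equiv), Et2O, −78 °C; MgBr2·OEt2; CuI (10 mol %), 7, THF, −40 to −20 °C; then H2O
Reagents that add atoms: none
Why: Iodine–lithium exchange proceeds with retention of alkene geometry and the derived alkenyl Grignard reagent opens (R)-epichlorohydrin at its unsubstituted oxirane carbon under copper catalysis (SN2), so that C9 is attached cis to C2 and the untouched stereocentre of the epichlorohydrin becomes C8 (R).

Step 6
Reactants: 10 chlorohydrin
Product: 11 bis-oxirane chlorohydrin (C1 R, C4 R, C5 S, C8 R, C10 S)
Conditions: VO(acac)2 (5 mol %), t-BuOOH, CH2Cl2, 0 °C to rt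
Reagents that add atoms: tert-butyl hydroperoxide CC(C)(C)OO
Why: Hydroxyl-directed vanadium-catalysed epoxidation of the homoallylic alcohol should pass through a chair-like vanadate transition state with the CH2Cl group on C8 equatorial (the axial alternative clashes with the C10 methyl group), which delivers oxygen to the face giving the 10S,1R cis-oxirane, and no other alkene is present.

Step 7
Reactants: 11 bis-oxirane chlorohydrin
Product: 13 vinyl carbinol (C8 R allylic alcohol with C7=CH2), via terminal oxirane 12 (not isolated)
Conditions: Me3SI, n-BuLi, THF, −10 °C to rt; then H2O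
Reagents that add atoms: trimethylsulfonium iodide C[S+](C)C.[I-]
Why: Dimethylsulfonium methylide first closes the chlorohydrin to the terminal oxirane 12, then opens it at CH2 and eliminates dimethyl sulfide (one-carbon homologation of an epoxide to an allylic alcohol), which makes C8 a vinyl carbinol without touching its configuration or the two hindered trisubstituted oxiranes.

Step 8
Reactants: 13 vinyl carbinol; 14 2-(bromomethyl)acrylic acid
Product: 16 2-(bromomethyl)acrylate ester of 13, via 2-(bromomethyl)acryloyl chloride 15 (not isolated)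
Conditions: 14, (COCl)2, DMF (cat), CH2Cl2, 0 °C to rt, evaporate; then 13, 2,6-lutidine, CH2Cl2, −40 to 0 °C
Reagents that add atoms: none
Why: O-acylation of the secondary alcohol by the acid chloride with a hindered pyridine base, which does not displace the allylic bromide, gives the metathesis substrate with retention at C8.

Step 9
Reactants: 16 2-(bromomethyl)acrylate ester
Product: 17 butenolide TBS ether [(5R)-3-(bromomethyl)furan-2(5H)-one carrying the bis-oxirane chain on C8]
Conditions: second-generation Grubbs catalyst RuCl2(=CHPh)(PCy3)(H2IMes) (5 mol %), CH2Cl2 (5 mM), 40 °C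
Reagents that add atoms: none
Why: Ring-closing metathesis of an allyl 2-substituted acrylate is the standard route to α-substituted butenolides, loss of ethylene drives closure of the lactone ring (C7=C11), and the ruthenium carbene tolerates oxiranes, the silyl ether and the allylic bromide.

Step 10
Reactants: 17 butenolide TBS ether
Product: 18 butenolide primary alcohol (C6–OH)
Conditions: HF·pyridine, pyridine, THF, 0 °C
Reagents that add atoms: none
Why: Pyridine-buffered HF cleaves the primary silyl ether faster than it opens trisubstituted oxiranes and is neither basic enough to deprotonate the butenolide at C8 nor nucleophilic enough to displace the bromide.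

Step 11
Reactants: 18 butenolide primary alcohol
Product: 19 seco-aldehyde (C6 = CHO, bromide on C13)
Conditions: Dess–Martin periodinane, NaHCO3, CH2Cl2, 0 °C to rt
Reagents that add atoms: none
Why: Buffered Dess–Martin oxidation converts the primary 2,3-epoxy alcohol into the epoxy aldehyde under neutral conditions without epimerising C5 or touching the allylic bromide.

Step 12
Reactants: 19 seco-aldehyde
Product: 21 macrocyclic 6R alcohol (1R,4R,5S,6R,7R,8R,10S)-1,10:4,5-diepoxy-6-hydroxygermacr-11(13)-en-12,8-olide, via allylchromium dichloride 20 (not isolated)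
Conditions: CrCl2 (10 equiv), THF, slow addition of 19 (final 2 mM), rt; then H2O
Reagents that add atoms: none
Why: Two equivalents of CrCl2 reduce the allylic C13–Br bond of 19 to the allylchromium species 20 (trivalent chromium), whose γ-carbon C7 adds to the chromium-bound C6 aldehyde through a closed six-membered chair transition state with allyl transposition, so that the C6–C7 bond forms while the double bond moves from C7=C11 to C11=C13. The closest known reaction type is the Nozaki–Hiyama (chromium Barbier) allylation, used intramolecularly to close the ten-membered ring of germacranolides from 2-(bromomethyl)enoates and epoxy aldehydes, and intermolecularly with 3-(bromomethyl)furan-2(5H)-ones as allyl donors. The ten-membered carbocycle closes in the 10-exo-trig mode at the aldehyde carbon and is the only ring formed, the lactone and both oxiranes being already present. C7 should be set by attack on the butenolide face opposite to the C9 substituent on C8, giving the trans-fused lactone; C6 should be set by the chair with C5 equatorial and C8 held trans to the CH2–Cr arm by the lactone ring, giving the 6,7-anti (6R) alcohol, which is inverted on purpose in step 14. The step needs activation of the allyl bromide in the presence of two oxiranes and an aldehyde, γ- over α-attack, and ring closure over oligomerisation; the first two follow from the known behaviour of CrCl2 and allylchromium reagents, the last from high dilution and from the two cis-oxiranes, which act like cis-alkenes and fold C6 towards C7.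

Step 13
Reactants: 21 macrocyclic 6R alcohol
Product: 23 diol (1R,4R,5S,6R,7R,8R,10S,11R)-1,10:4,5-diepoxy-6,11-dihydroxygermacran-12,8-olide, via C11 hydroperoxide 22 (not isolated)
Conditions: Mn(dpm)3 (dpm = 2,2,6,6-tetramethylheptane-3,5-dionate, 10 mol %), PhSiH3, O2 (1 atm), i-PrOH/CH2Cl2, 0 °C to rt
Reagents that add atoms: dioxygen O=O
Why: Mukaiyama hydration (hydrogen-atom transfer from a manganese hydride to C13, capture of the tertiary C11 radical by O2, reduction of the hydroperoxide) turns the exo-methylene into the C13 methyl and the C11 hydroxyl, and oxygen is expected on the lactone face anti to H7, the face attacked in selenenylation and hydroxylation of trans-fused α-methyl lactones, which gives 11R.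

Step 14
Reactants: 23 diol; 24 angelic acid
Product: 25 6S angelate (1R,4R,5S,6S,7S,8R,10S,11R)-6-angeloyloxy-1,10:4,5-diepoxy-11-hydroxygermacran-12,8-olide
Conditions: 24, PPh3, DIAD, toluene, 0 °C to rt
Reagents that add atoms: none
Why: Mitsunobu esterification activates only the secondary C6 hydroxyl (the tertiary C11–OH cannot react) and the angelate anion displaces the oxyphosphonium group with inversion, converting 6R into the 6S angelate under neutral conditions that should not isomerise angelate to tiglate.

Step 15
Reactants: 25 6S angelate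
Product: 26 CNP0219924.2 (target)
Conditions: LiN(SiMe3)2, THF, −78 °C; angelic anhydride, −78 to 0 °C
Reagents that add atoms: angelic anhydride C/C=C(/C)C(=O)OC(=O)/C(C)=C\C
Why: Acylation of the preformed lithium alkoxide of the tertiary α-hydroxy lactone with angelic anhydride at low temperature (alkoxide acylation, no acylpyridinium intermediate and hence no Z to E isomerisation) installs the second angelate, and a possible 1,3-acyl shift from O6 to O11 in the alkoxide is harmless because both positions end as angelates.

## Compound list

1 | nerol, (2Z)-3,7-dimethylocta-2,6-dien-1-ol | CC(C)=CCC/C(C)=C\CO | starting material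
2 | (2S,3R)-2,3-epoxynerol, [(2S,3R)-3-methyl-3-(4-methylpent-3-en-1-yl)oxiran-2-yl]methanol | CC(C)=CCC[C@@]1(C)O[C@H]1CO | intermediate
3 | TBS ether of 2 | CC(C)=CCC[C@@]1(C)O[C@H]1CO[Si](C)(C)C(C)(C)C | intermediate
4 | ozonide of 3 (3,3-dimethyl-1,2,4-trioxolane, both epimers at the trioxolane CH) | CC1(C)OOC(CC[C@@]2(C)O[C@H]2CO[Si](C)(C)C(C)(C)C)O1 | intermediate
5 | C1 aldehyde, 3-[(2R,3S)-3-{[tert-butyl(dimethyl)silyl]oxymethyl}-2-methyloxiran-2-yl]propanal | O=CCC[C@@]1(C)O[C@H]1CO[Si](C)(C)C(C)(C)C | intermediate
6 | (Z)-vinyl iodide (I on C10, cis to C2) | C/C(I)=C/CC[C@@]1(C)O[C@H]1CO[Si](C)(C)C(C)(C)C | intermediate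
7 | (R)-epichlorohydrin, (2R)-2-(chloromethyl)oxirane | ClC[C@H]1CO1 | starting material
8 | alkenyllithium (Li in place of I of 6, geometry retained) | C/C([Li])=C/CC[C@@]1(C)O[C@H]1CO[Si](C)(C)C(C)(C)C | intermediate
9 | alkenylmagnesium bromide (MgBr in place of I of 6) | C/C([Mg]Br)=C/CC[C@@]1(C)O[C@H]1CO[Si](C)(C)C(C)(C)C | intermediate
10 | chlorohydrin (C8 R, Z-C1=C10, C4 R, C5 S) | ClC[C@@H](C/C(C)=C\CC[C@@]1(C)O[C@H]1CO[Si](C)(C)C(C)(C)C)O | intermediate
11 | bis-oxirane chlorohydrin (C1 R, C4 R, C5 S, C8 R, C10 S) | ClC[C@@H](C[C@]1(C)O[C@@H]1CC[C@@]2(C)O[C@H]2CO[Si](C)(C)C(C)(C)C)O | intermediate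
12 | terminal oxirane (C7–C8 oxirane, C8 R) | C1O[C@@H]1C[C@]2(C)O[C@@H]2CC[C@@]3(C)O[C@H]3CO[Si](C)(C)C(C)(C)C | intermediate
13 | vinyl carbinol (C8 R allylic alcohol) | C=C[C@@H](C[C@]1(C)O[C@@H]1CC[C@@]2(C)O[C@H]2CO[Si](C)(C)C(C)(C)C)O | intermediate
14 | 2-(bromomethyl)acrylic acid | OC(=O)C(=C)CBr | starting material
15 | 2-(bromomethyl)acryloyl chloride | ClC(=O)C(=C)CBr | intermediate
16 | 2-(bromomethyl)acrylate ester of 13 | C=C[C@@H](C[C@]1(C)O[C@@H]1CC[C@@]2(C)O[C@H]2CO[Si](C)(C)C(C)(C)C)OC(=O)C(=C)CBr | intermediate
17 | butenolide TBS ether, (5R)-3-(bromomethyl)furan-2(5H)-one with the bis-oxirane chain on C8 | BrCC1=C[C@@H](C[C@]2(C)O[C@@H]2CC[C@@]3(C)O[C@H]3CO[Si](C)(C)C(C)(C)C)OC1=O | intermediate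
18 | butenolide primary alcohol (C6–OH) | BrCC1=C[C@@H](C[C@]2(C)O[C@@H]2CC[C@@]3(C)O[C@H]3CO)OC1=O | intermediate
19 | seco-aldehyde (C6 = CHO; same spatial arrangement, C5 becomes R by CIP rank only) | BrCC1=C[C@@H](C[C@]2(C)O[C@@H]2CC[C@@]3(C)O[C@H]3C=O)OC1=O | intermediate
20 | allylchromium dichloride (Cr on C13, solvent ligands omitted) | Cl[Cr](Cl)CC1=C[C@@H](C[C@]2(C)O[C@@H]2CC[C@@]3(C)O[C@H]3C=O)OC1=O | intermediate
21 | (1R,4R,5S,6R,7R,8R,10S)-1,10:4,5-diepoxy-6-hydroxygermacr-11(13)-en-12,8-olide | O[C@@H]1[C@@H]2[C@@H](C[C@]3(C)O[C@@H]3CC[C@@]3(C)O[C@@H]13)OC(=O)C2=C | intermediate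
22 | C11 hydroperoxide of 23 (11R) | O[C@@H]1[C@@H]2[C@@H](C[C@]3(C)O[C@@H]3CC[C@@]3(C)O[C@@H]13)OC(=O)[C@]2(C)OO | intermediate
23 | (1R,4R,5S,6R,7R,8R,10S,11R)-1,10:4,5-diepoxy-6,11-dihydroxygermacran-12,8-olide | O[C@@H]1[C@@H]2[C@@H](C[C@]3(C)O[C@@H]3CC[C@@]3(C)O[C@@H]13)OC(=O)[C@]2(C)O | intermediate
24 | angelic acid, (2Z)-2-methylbut-2-enoic acid | C/C=C(/C)C(=O)O | starting material
25 | (1R,4R,5S,6S,7S,8R,10S,11R)-6-angeloyloxy-1,10:4,5-diepoxy-11-hydroxygermacran-12,8-olide | C/C=C(/C)C(=O)O[C@H]1[C@@H]2[C@@H](C[C@]3(C)O[C@@H]3CC[C@@]3(C)O[C@@H]13)OC(=O)[C@]2(C)O | intermediate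
26 | CNP0219924.2, (1R,4R,5S,6S,7S,8R,10S,11R)-6,11-bis(angeloyloxy)-1,10:4,5-diepoxygermacran-12,8-olide | C/C=C(/C)C(=O)O[C@H]1[C@@H]2[C@@H](C[C@]3(C)O[C@@H]3CC[C@@]3(C)O[C@@H]13)OC(=O)[C@]2(C)OC(=O)/C(C)=C\C | target

## Step count and risks

Total step count: 15. Longest linear sequence: 15 steps (nerol 1 to 26).

Three steps most likely to fail:

**Step 12 (macrocyclic allylation).** Oligomerisation by intermolecular allylation may outrun ring closure at the heterogeneous chromium surface. The α,β-epoxy aldehyde may be opened reductively by divalent chromium before the bromide is activated. The lactone acyl group may migrate to the new C6 chromium alkoxide. Fallback without a reducing metal, boron in place of chromium: it sets out from alcohol 18. Borylation of the allylic bromide with bis(pinacolato)diboron and Pd2(dba)3 (toluene, 50 °C) gives the allylboronate alcohol F1. Dess–Martin oxidation gives the boronate aldehyde F2. Heating F2 at high dilution in toluene (80 °C) should close the ring by thermal allylboration of the 2-(alkoxycarbonyl)allylboronate type through the same chair transition state. Hydrolysis of the borate on work-up brings the route back at 21.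

**Step 13 (hydration at C11).** Oxygen capture by the planar C11 radical may show poor facial selectivity, or the radical may be reduced early to the 11-methyl lactone. Polar fallback: it sets out from 21. Conjugate reduction with NaBH4 (MeOH, 0 °C) gives the 11,13-dihydro lactone F3, whose C11 configuration is erased in the next operation. The dianion (KN(SiMe3)2, 2.2 equiv, THF, −78 °C; the C6 alkoxide is a spectator) is hydroxylated with the Davis oxaziridine (2-(phenylsulfonyl)-3-phenyloxaziridine). Attack on the enolate face anti to H7 is expected, as in selenenylation of trans-fused lactones. The route is rejoined at 23.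

**Step 14 (Mitsunobu inversion at C6).** The hindered oxyphosphonium ion at C6, flanked by an oxirane and the ring fusion, may eliminate or not react. Inversion is also unwanted if the macrocyclisation gives the other C6 epimer. Redox fallback, stereoconvergent at C6: it sets out from 23. Dess–Martin oxidation gives the 6-ketone F4. Zn(BH4)2 (Et2O, −20 °C) should reduce this α,β-epoxy ketone under chelation control (zinc bridging the carbonyl and oxirane oxygens, hydride anti to C4) to the 6S diol F5. Either C6 epimer of 23 converges on F5. Double acylation of F5 with LiN(SiMe3)2 (2.5 equiv) and angelic anhydride, as in step 15, brings the route back at 26.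

## Further compounds

F1 | step 12 | allylboronate alcohol (pinacolboryl on C13, C6–OH) | CC1(C)OB(CC2=C[C@@H](C[C@]3(C)O[C@@H]3CC[C@@]4(C)O[C@H]4CO)OC2=O)OC1(C)C
F2 | step 12 | boronate aldehyde (pinacolboryl on C13, C6 = CHO) | CC1(C)OB(CC2=C[C@@H](C[C@]3(C)O[C@@H]3CC[C@@]4(C)O[C@H]4C=O)OC2=O)OC1(C)C
F3 | step 13 | 11,13-dihydro lactone (6R alcohol, C13 methyl, H on C11 anti to H7) | O[C@@H]1[C@@H]2[C@@H](C[C@]3(C)O[C@@H]3CC[C@@]3(C)O[C@@H]13)OC(=O)[C@H]2C
F4 | step 14 | 6-ketone of 23 (6-oxo, 11R hydroxyl) | O=C1[C@@H]2[C@@H](C[C@]3(C)O[C@@H]3CC[C@@]3(C)O[C@@H]13)OC(=O)[C@]2(C)O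
F5 | step 14 | 6S diol (C6 epimer of 23) | O[C@H]1[C@@H]2[C@@H](C[C@]3(C)O[C@@H]3CC[C@@]3(C)O[C@@H]13)OC(=O)[C@]2(C)O
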